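The readings were computed with constants of no real substance; scatter was added.

Starting material left over in violet at 22 h was 23.56 mM, and the green flask, charged like violet, asks what remains at 44 h. Starting material is the limiting reagent. One coupling partner goes with each one turned, so the excess of partner stays at 0.100 M in violet.

the same everywhere: starting material 50.0 mM

| charge | coupling partner | free catalyst | time |
|---|---|---|---|
| violet | 150 mM | 2.50 mM |  |
| teal | 150 mM | 1.30 mM |  |
| blue | 220 mM | 2.50 mM |  |
| green | 150 mM | 2.50 mM | 44 h |

| violet run: time / h | violet run: [starting material] / mM | teal run: time / h | teal run: [starting material] / mM | blue run: time / h | blue run: [starting material] / mM |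
|---|---|---|---|---|---|
| 2.8 | 47.53 | 2.8 | 49.08 | 2.8 | 46.38 |
| 5.5 | 43.58 | 5.5 | 47.02 | 5.5 | 40.97 |
| 8.2 | 39.35 | 8.2 | 45.78 | 8.2 | 34.57 |
| 11 | 36.07 | 11 | 43.30 | 11 | 29.97 |
| 14 | 32.03 | 14 | 41.62 | 14 | 25.12 |
| 16 | 29.78 | 16 | 40.19 | 16 | 22.00 |
| 19 | 26.57 | 19 | 38.31 | 19 | 18.37 |
| 22 | 23.56 | 22 | 36.83 | 22 | 15.30 |

(each reading ± 0.2 mM)

- order of the initial rate in [coupling partner], near the charge of the violet run, the rate being that where two percent of its starting material are product
- order of the initial rate in [free catalyst], near the charge of the violet run, the rate being that where two percent of its starting material are product
- starting material in the green run at 44 h, as a share of the starting material charged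

- Overall: starting material + coupling partner -> product, with free catalyst as catalyst.
- Constant volume, constant temperature.
- The analysis sees a species whether free or bound.
- An order is taken over about fifteen percent of the charge, up and down.

I wanted a quantity that strips starting material and partner out of a rate. From 16 h to 22 h violet gave 0.307 /M/h for the loss per hour divided by starting material and by partner at mid-stretch, which I call the pair pace.

I turned the partner first. By hand, more partner should leave the pair pace unchanged at equal starting material if the rate follows partner in proportion. Blue, with an excess of 0.170 M, gave 0.313 /M/h from 11 h to 16 h, at nearly the level of that violet stretch, so it matched.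

Next I turned the catalyst. By hand, the teal charge should scale the pair pace by 0.520. Teal late gave 0.105 /M/h. Violet at a similar level, from 5.5 h to 11 h, gave 0.245 /M/h. The ratio read 0.428, smaller than the charges' ratio. It looked as if 0.402 mM of each charge did no work.

Last came time. With a constant excess and a constant pair pace, the logarithm of starting material over starting material plus excess falls by excess times pair pace each hour. But violet's pair pace rose as starting material fell. I read that as a fast equilibrium holding catalyst on starting material. So for green after 22 h I used blue's last stretch, at the same catalyst charge and lower levels, with a pair pace of 0.317 /M/h. That left 21.0%.

The orders belong to the slow start: violet lost 0.882 mM/h at first, then 1.46 mM/h. I gave them no number, and expected that they would lie below the later orders.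

The forecast gave 0.75, 0.78 and 16.5%, with this ground: “Two percent conversion, however, falls inside the lag”.

The simulation gave 0.67, 0.79 and 19.8%, so my green share stood 1.2 percentage points higher.

    active catalyst + starting material ⇌ catalyst-substrate complex, settled at all times (17.30 /M)
    catalyst-substrate complex + coupling partner → product + active catalyst + by-product (12.20 /M/h)
    free catalyst → active catalyst (0.6948 /h)
    active catalyst + impurity → spent catalyst

In violet, free catalyst became active catalyst with a lifetime of 1.44 h, and the impurity took the first 0.394 mM at once, leaving spent catalyst. The coupling step ran through the catalyst-substrate complex, which in green held about 46.4% of the working catalyst at the level of starting material charged and about 14.6% at 44 h. In teal, violet's late pair pace times 0.428 put the point where half of the charge has turned at 44.6 h, and the run reached it at 45.4 h.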